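If a flask has stopped before its first reading, the clock tells us little, and the recipe must tell us where it stops.

| flask | substrate | partner | free catalyst | remark | time |
|---|---|---|---|---|---|
| summer | 0.067 M | 0.70 equiv | 0.15 mol% | run made earlier |  |
| spring | 0.48 M | 0.70 equiv | 0.15 mol% | run made earlier |  |
| alder | 0.14 M | 0.700 equiv | 0.15 mol% |  | 5.0 h |
| birch | 0.10 M | 0.700 equiv | 0.15 mol% |  | 5.0 h |
| ash | 0.30 M | 0.700 equiv | 0.15 mol% |  | 5.0 h |
| elm | 0.050 M | 0.700 equiv | 0.15 mol% |  | 5.0 h |

- summer (time / h: product / %, substrate / %): 0.417: 7, 89; 1.00: 8, 94; 2.00: 4, 96; 5.00: 9, 93
- spring (time / h: product / %, substrate / %): 0.417: 26, 74; 1.00: 27, 73; 2.00: 27, 73; 5.00: 28, 70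

(standard deviation of a reading: 2 percentage points)

- all flasks from highest to lowest amount of product, in percent of the substrate charged, at 5.0 h (alder / birch / ash / elm)
- the same order at 20 h (alder / birch / ash / elm)
- the amount of product, in percent of the substrate charged of the flask you put first, at 5.0 h
- the amount of product, in percent of the substrate charged of the flask you put last, at 5.0 h

- the analysis behind the earlier runs scatters by 2 percentage points, standard deviation

Both earlier runs look stopped. From 0.417 h to 5.00 h the spring run moves from 26% to 28% of product, close to the scatter of 2 percentage points, and the summer run from 7% to 9%, with a dip to 4% between. We therefore read each as a balance (thermodynamic control) in which substrate and partner join to give product. Partner and catalyst are charged in the same proportion everywhere, so the flasks differ in the substrate charge c, and we hold c against a second amount.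

That amount is the balance concentration c*. Let x be the fraction of substrate turned to product. Multiply the substrate fraction left by the partner left, 0.7 minus x, and by c, then divide by x. The mean spring reading of 27.0% gives c* = 0.558 M. The mean summer reading of 7.00% gives 0.561 M, which is about the same, at a very different charge.

Running the rule backwards, we expect 20.9% in ash, whose charge is the largest, and 5.47% in elm, whose charge is the smallest.

The forecast gives ash > alder > birch > elm at 5.0 h and ash > alder > birch > elm at 20 h, with 21% and 5.5%, on the ground that “each has stalled at a plateau”.

The flasks give ash > alder > birch > elm at 5.0 h and ash > alder > birch > elm at 20 h, with 22.1% in ash and 5.97% in elm.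

    substrate + free catalyst ⇌ catalyst intermediate A (K = 17.0 M⁻¹, k = 16.0 M⁻¹ s⁻¹)
    partner + catalyst intermediate A ⇌ catalyst intermediate B (K = 6.50 M⁻¹, k = 13.0 M⁻¹ s⁻¹)
    catalyst intermediate B ⇌ catalyst intermediate C (K = 0.310, k = 0.900 s⁻¹)
    catalyst intermediate C ⇌ free catalyst + product (K = 0.0580 M, k = 35.0 s⁻¹)

In elm, half of the turnover up to 5.00 h of substrate and free catalyst into catalyst intermediate A was done by 0.145 h, and >99.9% of it by 2.50 h, when substrate stood at 94.0% of its charge. From 2.50 h to 50.0 h, elm held 5.97% of product. At 5.0 h, ash held 22.1% against 20.9% from c*, and elm 5.97% against 5.47%. For the flask like elm but charged at 0.12 M, with the same equivalents and loadings, c* gives 11.2%, and that flask holds 12.1% of product at 5.00 h.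

(The data are simulated for an exercise, and the scatter is random.)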